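# Synthesis plan for 3-O-caffeoyl-4-O-(p-coumaroyl)quinic acid (22) from (−)-shikimic acid

## The problem

The target 22 is a single cyclohexane with a quaternary carbon C1 (tertiary hydroxyl and the carboxyl carbon C7) and three contiguous carbinol carbons C3, C4 and C5; quinic acid locants are used throughout, so O3 is cis to O4 and to O1, and O5 is trans to O4 and cis to C7. An (E)-caffeate sits on O3 and an (E)-p-coumarate on O4, while O1, O5 and the carboxyl group are free. No rings have to be joined, so the task is to fix four stereocentres on one ring and to tell four hydroxyls and one carboxyl apart. C3, C4 and C5 have the configuration of (−)-shikimic acid 1 and can be bought, but C1 is separated from them by the methylenes C2 and C6, so its hydroxyl needs an external control element. The cinnamate esters do not survive hydride, hydrogenation or strong oxidants, and under base the acyl groups wander between O3, O4 and O5; all redox work therefore has to precede acylation, and the closing steps have to be acidic or neutral. The feature that makes the key step possible is that the ring of 22 is that of 1 plus water across C1=C2: with C7 at the alcohol level it is a primary allylic hydroxyl that can carry a titanium tartrate peroxide to one face of C1=C2, after which hydride can enter at the secondary C2. A second useful feature is that C7 and O5 are cis, so a 1,5-lactone masks both at once and inverts the chair, which makes O3–H equatorial and O4–H axial.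

## Retrosynthesis

**22 ⇒ 21 ⇒ 20.** No skeletal bond is cut first. 22 is traced to lactone 21 by re-closing the C7–O5 ester bond and capping the three phenols as acetates, and 21 to 20 by placing a 2,2,2-trichloroethyl carbonate (Troc) on O1. The lactone is preferred to an open carboxylic ester because it protects O5 and C7 with one bond and fixes the conformation needed below. The forward reactions must be non-basic: reductive loss of the carbonate, then acidic hydrolysis of the lactone and the aryl acetates.

**20 ⇒ 16 + 18 and 16 ⇒ 12 + 14.** The two ester C–O bonds are cut, the one at O4 first and the one at O3 second. This leaves the lactone diol 12 and the acetylated acids 14 and 18, which come from caffeic acid 13 and p-coumaric acid 17. In the lactone chair O3–H is equatorial and O4–H axial, so the forward order is O3 and then O4. In the open chair O3 would be axial and O4 equatorial beside a bulky O5 group, with no dependable preference. O1 is blocked because the tertiary hydroxyl could compete with the hindered O4–H in the second esterification.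

**12 ⇒ 11 ⇒ 10 ⇒ 9 ⇒ 8.** These are protecting-group and lactone adjustments. The diol of 12 is re-masked as the acetonide (11), the carbonate is removed (10), the C7–O5 bond is cut (9) and O5 is re-silylated (8). Acid 8 is much simpler: one free tertiary hydroxyl, one acid, and O5 already told apart from O3 and O4. The forward steps are routine (fluoride, acid-catalysed lactonisation, chloroformate, aqueous acid).

**8 ⇒ 7.** The oxidation level of C7 is changed from acid to primary alcohol. The cut is needed because only the alcohol can direct the epoxidation. The forward oxidation has to take a primary alcohol next to a tertiary one to the acid without glycol cleavage.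

**7 ⇒ 6.** The C2–H bond of 7 is replaced by a C2–O bond, which gives oxirane 6. Direct hydration of the alkene would offer neither facial nor positional control, and dihydroxylation would leave a C2 hydroxyl to be removed. The epoxide brings oxygen to C1 on a defined face, and C2 is the less substituted carbon for hydride.

**6 ⇒ 5 (key disconnection).** The C1–O and C2–O bonds of the oxirane are cut to give allylic alcohol 5. The conjugated ester 4 resists electrophilic oxygen transfer, and oxidants that ignore the hydroxyl would follow the bias of the ring. The allylic alcohol allows the Sharpless asymmetric epoxidation, in which the reagent chooses the face. The forward reaction must place oxygen on the face of O3 and O4.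

**5 ⇒ 4 ⇒ 3 ⇒ 1.** The ester is reduced, O5 silylated and the cis-3,4-diol ketalised, starting from the methyl ester of 1. C3, C4 and C5 are bought with their absolute configuration. Only the cis pair O3/O4 closes a dioxolane readily, so O5 is differentiated at once.

## Roads not taken

Alternative 1: The ring would be cut at C1–C6 and C2–C3 into buta-1,3-diene A2 and 2-(benzoyloxy)acrolein A3. In the forward direction a chiral acid catalyst would steer the Diels–Alder reaction of A2 with A3 to (S)-1-formylcyclohex-3-en-1-yl benzoate A1, which already holds C1 with its oxygen and C7. Merits: A2 and A3 are cheap, and the ring and C1 are formed in one catalytic step. The classical relay from A1 (aldehyde oxidation, halolactonisation onto C5, elimination, cis-dihydroxylation away from the lactone bridge) would reach a 1-O-acyl lactone diol like 12 in about five steps, which is clearly shorter than the ten steps needed here. Weak points: A2 is a gaseous and weakly reactive diene, and high enantioselectivity with dienophiles such as A3 is established mainly for more reactive dienes. The centre of A1 set by the catalyst is the only source of absolute configuration, so any shortfall reaches C3, C4 and C5 as the enantiomer and cannot be removed by separating diastereomers. The benzoate on O1 of A1 cannot be removed beside cinnamates and would have to be exchanged. Comparison: the road through A1 is shorter to the core, and the chosen plan is longer. Against that, the chosen plan buys three centres with secured configuration and forms the fourth under reagent control, where a wrong-face product is a separable diastereomer.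

Alternative 2: The ring would be cut at C5–C6 and C1–C2 into phosphoenolpyruvate A5 and D-erythrose 4-phosphate A6. In one pot the aldolase-type synthase that opens the shikimate pathway would add C3 of A5 to the aldehyde of A6 (bond C5–C6), and the cyclase that follows it would close the ring by intramolecular aldol addition (bond C1–C2) to give 3-dehydroquinic acid A4. Merits: all carbon–carbon bonds and C1, C4 and C5 of A4 are set in water without protecting groups, and no route to the core is shorter or more atom-economic. Weak points: A6 is costly and unstable, and both enzymes must be produced. The cyclase needs a nicotinamide cofactor and a divalent metal ion. A4 still needs a face-selective reduction at C3 to give (−)-quinic acid A7, which is an undifferentiated polyol acid and itself an inexpensive article of commerce. The whole differentiation endgame would then start from A7. Comparison: as a supply of the bare core this road, or the simple purchase of A7, is better, since the acetonide lactone 10 lies one acid-catalysed step from A7 against eight steps here. The chosen plan sets against this that it uses bench chemistry only, has O5 separated from O3 and O4 from the second step, and passes through oxirane 6, from which C2 can be labelled or substituted.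

Alternative 3: The cis-diol bond C3–C4 would be cut, which gives the acyclic dialdehyde methyl 2,4-bis(benzyloxy)-2-(2-oxoethyl)-5-oxopentanoate A9. SmI2 (divalent samarium) would reduce both aldehydes of A9, and the ketyl coupling would close the ring to methyl 1,5-di-O-benzylquinate A8. Merits: ring closure and both carbinol centres arise in one step as the cis-diol. A8 has O3 and O4 free and O1 and O5 protected, a pattern the chosen plan reaches only at step 10 with 12. Weak points: A9 has a quaternary α-alkoxy ester centre and a remote secondary centre, and needs its own multi-step asymmetric synthesis. The orientation of the new diol of A8 relative to C5 and C1 depends on the substrate. The benzyl ethers of A8 cannot be hydrogenolysed once the cinnamates are in place. In the open chair of A8 the reactivity order of O3 and O4 is less predictable than in the lactone. Comparison: the road through A8 is more direct in protecting-group terms. The chosen plan sets against this a starting material that already contains three of the four centres.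

Key step: step 4

## Route

Abbreviations: TBS = tert-butyldimethylsilyl, TES = triethylsilyl, Troc = 2,2,2-trichloroethoxycarbonyl, quinide = quinic acid 1,5-lactone.

Assumption: ring positions carry the current quinic acid locants (carboxyl on C1, lactone-forming hydroxyl on C5), which makes the target the 3-O-caffeoyl-4-O-(p-coumaroyl) ester; the shikimate-derived compounds carry the same locants.

Step 1
Reactants: 1 (−)-shikimic acid
Product: 3 methyl 3,4-O-isopropylidene-shikimate, via methyl shikimate 2 (not isolated)
Conditions: CSA (10 mol%), MeOH, reflux; evaporate; then 2,2-dimethoxypropane, acetone, rt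
Reagents that add atoms: methanol CO; 2,2-dimethoxypropane COC(C)(C)OC
Why: Fischer esterification followed by acid-catalysed transketalisation with the same catalyst; only the cis-3,4-diol closes a dioxolane readily on the cyclohexene, so O5 stays free, and no stereocentre is touched.

Step 2
Reactants: 3 methyl 3,4-O-isopropylidene-shikimate
Product: 4 methyl 5-O-TBS-3,4-O-isopropylidene-shikimate
Conditions: TBSCl, imidazole, DMF, 40 °C
Reagents that add atoms: tert-butyldimethylsilyl chloride CC(C)(C)[Si](C)(C)Cl
Why: Imidazole-assisted silylation of the only free hydroxyl; the silyl ether keeps O5 off titanium in step 4 and is stable to the hydride and oxidation steps.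

Step 3
Reactants: 4 methyl 5-O-TBS-3,4-O-isopropylidene-shikimate
Product: 5 5-O-TBS-3,4-O-isopropylidene-shikimyl alcohol
Conditions: iBu2AlH (2.5 equiv), CH2Cl2, −78 → 0 °C; aqueous Rochelle salt
Reagents that add atoms: none
Why: 1,2-Reduction of the conjugated ester by the aluminium hydride leaves alkene, acetonide and silyl ether intact and turns an electron-poor alkene into a primary allylic alcohol that can bind titanium.

Step 4
Reactants: 5 5-O-TBS-3,4-O-isopropylidene-shikimyl alcohol
Product: 6 (1S,2S)-1,2-epoxy-5-O-TBS-3,4-O-isopropylidene-shikimyl alcohol
Conditions: Ti(OiPr)4 (1.1 equiv), L-(+)-diethyl tartrate (1.3 equiv), tBuOOH (2 equiv, anhydrous, in decane), 4 Å molecular sieves, CH2Cl2, −20 °C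
Reagents that add atoms: tert-butyl hydroperoxide CC(C)(C)OO
Why: Sharpless asymmetric epoxidation: the C7 alkoxide and the hydroperoxide replace isopropoxide on the dimeric titanium tartrate (tetravalent titanium), and the C1=C2 π bond attacks the activated peroxide oxygen, so both C–O bonds form on one face in a single step. The oxirane therefore closes by concerted oxygen-atom transfer, a [2+1] addition, and not by a stepwise ring closure. The closest known cases are cyclohex-1-enylmethanol and other 2,3-disubstituted primary allylic alcohols, a favourable substrate class for this reagent. C1 is set by the tartrate: L-(+)-diethyl tartrate gives the 2S configuration at the carbinol-bearing carbon of (E)-2-alkenols, and with C7, C6 and C3 placed on that model the oxygen is delivered to the face of O3 and O4, which is C1 = S in 6. C2 follows from the suprafacial delivery and is only a transient centre, removed in step 5. The selectivity needed is facial, and the cis-fused acetonide may favour the opposite face, so a full equivalent of the titanium tartrate is used so that reagent control dominates, as in mismatched epoxidations of primary allylic alcohols with an alkoxy stereocentre next to the alkene. O5 is silylated so that C7–OH is the only hydroxyl on titanium, and low temperature with sieves limits opening of the epoxy alcohol by isopropoxide.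

Step 5
Reactants: 6 (1S,2S)-1,2-epoxy-5-O-TBS-3,4-O-isopropylidene-shikimyl alcohol
Product: 7 5-O-TBS-3,4-O-isopropylidene-quinyl alcohol
Conditions: LiAlH4, THF, 0 → 50 °C; aqueous NaOH work-up
Reagents that add atoms: none
Why: Nucleophilic hydride opens the trisubstituted oxirane by SN2 attack at the secondary C2, anti to the oxirane oxygen (trans-diaxial opening), the usual course for 2,3-epoxy alcohols whose carbinol-bearing oxirane carbon is fully substituted; the C1–O bond is not broken, so C1 keeps its configuration and C2 becomes the methylene.

Step 6
Reactants: 7 5-O-TBS-3,4-O-isopropylidene-quinyl alcohol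
Product: 8 5-O-TBS-3,4-O-isopropylidene-quinic acid
Conditions: TEMPO (cat.), NaOCl (cat.), NaClO2 (2 equiv), MeCN/phosphate buffer pH 6.7, 35 °C
Reagents that add atoms: sodium chlorite [Na+].[O-]Cl=O
Why: TEMPO-mediated oxidation with chlorite as terminal oxidant takes the primary alcohol through the aldehyde to the acid at near-neutral pH; the tertiary hydroxyl cannot be oxidised, and primary/tertiary 1,2-diols give α-hydroxy acids under these conditions without C–C cleavage.

Step 7
Reactants: 8 5-O-TBS-3,4-O-isopropylidene-quinic acid
Product: 9 3,4-O-isopropylidene-quinic acid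
Conditions: TBAF (3 equiv), THF, rt; then aqueous HCl to pH 3
Reagents that add atoms: none
Why: Fluoride-induced cleavage of the secondary silyl ether; acetonide and α-hydroxy carboxylate are inert to fluoride, and brief mild acidification returns the free acid.

Step 8
Reactants: 9 3,4-O-isopropylidene-quinic acid
Product: 10 3,4-O-isopropylidene-1,5-quinide
Conditions: TsOH·H2O (5 mol%), toluene, reflux, Dean–Stark trap
Reagents that add atoms: none
Why: Acid-catalysed lactonisation with azeotropic removal of water; C7 and O5 are cis, so only the five-membered 1,5-lactone can form (5-exo-trig attack of O5 on the carboxyl carbon), and no stereocentre changes.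

Step 9
Reactants: 10 3,4-O-isopropylidene-1,5-quinide
Product: 11 1-O-Troc-3,4-O-isopropylidene-1,5-quinide
Conditions: TrocCl (3 equiv), pyridine, DMAP (0.5 equiv), CH2Cl2, 0 °C → rt
Reagents that add atoms: 2,2,2-trichloroethyl chloroformate ClC(=O)OCC(Cl)(Cl)Cl
Why: DMAP-catalysed carbonate formation on the only free hydroxyl, a tied-back tertiary α-hydroxy lactone that accepts acyl chlorides; the carbonate blocks O1 during both esterifications and is stable to acid.

Step 10
Reactants: 11 1-O-Troc-3,4-O-isopropylidene-1,5-quinide
Product: 12 1-O-Troc-1,5-quinide
Conditions: TFA/H2O/CH2Cl2 (9:1:10), 0 °C → rt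
Reagents that add atoms: none
Why: Acidic hydrolysis of the isopropylidene acetal; carbonate and lactone tolerate brief aqueous acid, and the diol emerges with O3–H equatorial and O4–H axial on the lactone-locked chair.

Step 11
Reactants: 13 caffeic acid
Product: 14 (E)-3,4-diacetoxycinnamic acid
Conditions: Ac2O, pyridine, DMAP (cat.), 0 °C → rt; then water
Reagents that add atoms: acetic anhydride CC(=O)OC(C)=O
Why: Acetylation of both phenols (the mixed anhydride at the carboxyl is hydrolysed on aqueous work-up); the acetates stop the catechol from acylating or oxidising and fall off under the final acidic conditions.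

Step 12
Reactants: 12 1-O-Troc-1,5-quinide; 14 (E)-3,4-diacetoxycinnamic acid
Product: 16 3-O-(3,4-diacetoxycinnamoyl)-1-O-Troc-1,5-quinide, via 3,4-diacetoxycinnamoyl chloride 15 (not isolated)
Conditions: 14, (COCl)2, DMF (cat.), CH2Cl2, 0 °C → rt, evaporate; then 12 (1.0 equiv), pyridine, CH2Cl2, −30 → 0 °C
Reagents that add atoms: none
Why: Acid chloride formation under DMF catalysis and esterification; with one equivalent at low temperature and pyridine as the only base, the equatorial O3–H should react ahead of the axial, doubly flanked O4–H, the preference known from selective silylation and acylation of quinide diols, and the E geometry is untouched.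

Step 13
Reactants: 17 p-coumaric acid
Product: 18 (E)-4-acetoxycinnamic acid
Conditions: Ac2O, pyridine, DMAP (cat.), 0 °C → rt; then water
Reagents that add atoms: acetic anhydride CC(=O)OC(C)=O
Why: Acetylation of the phenol as in step 11, so that the acid chloride can be made and the phenol does not compete as a nucleophile.

Step 14
Reactants: 16 3-O-(3,4-diacetoxycinnamoyl)-1-O-Troc-1,5-quinide; 18 (E)-4-acetoxycinnamic acid
Product: 20 4-O-(4-acetoxycinnamoyl)-3-O-(3,4-diacetoxycinnamoyl)-1-O-Troc-1,5-quinide, via 4-acetoxycinnamoyl chloride 19 (not isolated)
Conditions: 18, (COCl)2, DMF (cat.), CH2Cl2, 0 °C → rt, evaporate; then 16, DMAP (0.3 equiv), pyridine, CH2Cl2, rt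
Reagents that add atoms: none
Why: DMAP-catalysed esterification of the remaining hindered axial hydroxyl with excess acid chloride; O1 is blocked, so O4 is the only nucleophile, and the weakly basic medium is chosen to keep the 3-O-acyl group in place.

Step 15
Reactants: 20 4-O-(4-acetoxycinnamoyl)-3-O-(3,4-diacetoxycinnamoyl)-1-O-Troc-1,5-quinide
Product: 21 4-O-(4-acetoxycinnamoyl)-3-O-(3,4-diacetoxycinnamoyl)-1,5-quinide
Conditions: Zn dust, AcOH/THF, rt
Reagents that add atoms: none
Why: Reductive β-elimination of the trichloroethyl carbonate by zinc (loss of 1,1-dichloroethene and CO2) frees O1 under mildly acidic conditions that should leave cinnamates, aryl acetates and the lactone untouched.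

Step 16
Reactants: 21 4-O-(4-acetoxycinnamoyl)-3-O-(3,4-diacetoxycinnamoyl)-1,5-quinide
Product: 22 3-O-caffeoyl-4-O-(p-coumaroyl)quinic acid
Conditions: 2 M aqueous HCl/THF (1:3), rt
Reagents that add atoms: water O
Why: Acid-catalysed hydrolysis cleaves the three aryl acetates and opens the strained α-hydroxy γ-lactone, while the conjugated secondary cinnamates hydrolyse much more slowly; the acidic medium suppresses acyl migration between O3, O4 and O5, and this is the established way of releasing acyl quinic acids from acetylated acyl quinides.

## Compound list

1 | (−)-shikimic acid, (3R,4S,5R)-3,4,5-trihydroxycyclohex-1-ene-1-carboxylic acid | O[C@H]1[C@H](O)CC(C(=O)O)=C[C@H]1O | starting material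
2 | methyl shikimate, methyl (3R,4S,5R)-3,4,5-trihydroxycyclohex-1-ene-1-carboxylate | O[C@H]1[C@H](O)CC(C(=O)OC)=C[C@H]1O | intermediate
3 | methyl 3,4-O-isopropylidene-shikimate (cis-fused dioxolane on O3/O4, free 5-OH trans to O4) | CC1(C)O[C@H]2[C@H](O)CC(C(=O)OC)=C[C@H]2O1 | intermediate
4 | methyl 5-O-TBS-3,4-O-isopropylidene-shikimate | CC1(C)O[C@H]2[C@H](O[Si](C)(C)C(C)(C)C)CC(C(=O)OC)=C[C@H]2O1 | intermediate
5 | 5-O-TBS-3,4-O-isopropylidene-shikimyl alcohol (C7 hydroxymethyl on C1 of the cyclohexene; C3, C4, C5 as in 1) | CC1(C)O[C@H]2[C@H](O[Si](C)(C)C(C)(C)C)CC(CO)=C[C@H]2O1 | intermediate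
6 | (1S,2S)-1,2-epoxy-5-O-TBS-3,4-O-isopropylidene-shikimyl alcohol (oxirane oxygen cis to O3 and O4, trans to O5) | CC1(C)O[C@H]2[C@H](O[Si](C)(C)C(C)(C)C)C[C@@]3(CO)O[C@H]3[C@H]2O1 | intermediate
7 | 5-O-TBS-3,4-O-isopropylidene-quinyl alcohol (C1–OH cis to O3/O4, C7 hydroxymethyl cis to O5) | CC1(C)O[C@H]2[C@H](O[Si](C)(C)C(C)(C)C)C[C@](O)(CO)C[C@H]2O1 | intermediate
8 | 5-O-TBS-3,4-O-isopropylidene-quinic acid | CC1(C)O[C@H]2[C@H](O[Si](C)(C)C(C)(C)C)C[C@](O)(C(=O)O)C[C@H]2O1 | intermediate
9 | 3,4-O-isopropylidene-quinic acid | CC1(C)O[C@H]2[C@H](O)C[C@](O)(C(=O)O)C[C@H]2O1 | intermediate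
10 | 3,4-O-isopropylidene-1,5-quinide (lactone between C7 and O5, free tertiary 1-OH) | CC1(C)O[C@H]2[C@H]3C[C@](O)(C(=O)O3)C[C@H]2O1 | intermediate
11 | 1-O-Troc-3,4-O-isopropylidene-1,5-quinide | CC1(C)O[C@H]2[C@H]3C[C@](OC(=O)OCC(Cl)(Cl)Cl)(C(=O)O3)C[C@H]2O1 | intermediate
12 | 1-O-Troc-1,5-quinide (3-OH equatorial, 4-OH axial, cis to each other) | O[C@H]1[C@H]2C[C@](OC(=O)OCC(Cl)(Cl)Cl)(C(=O)O2)C[C@H]1O | intermediate
13 | caffeic acid, (E)-3,4-dihydroxycinnamic acid | O=C(O)/C=C/c1ccc(O)c(O)c1 | starting material
14 | (E)-3,4-diacetoxycinnamic acid | CC(=O)Oc1ccc(/C=C/C(=O)O)cc1OC(C)=O | intermediate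
15 | (E)-3,4-diacetoxycinnamoyl chloride | CC(=O)Oc1ccc(/C=C/C(=O)Cl)cc1OC(C)=O | intermediate
16 | 3-O-[(E)-3,4-diacetoxycinnamoyl]-1-O-Troc-1,5-quinide (free axial 4-OH) | O[C@H]1[C@H]2C[C@](OC(=O)OCC(Cl)(Cl)Cl)(C(=O)O2)C[C@H]1OC(=O)/C=C/c1ccc(OC(C)=O)c(OC(C)=O)c1 | intermediate
17 | p-coumaric acid, (E)-4-hydroxycinnamic acid | O=C(O)/C=C/c1ccc(O)cc1 | starting material
18 | (E)-4-acetoxycinnamic acid | CC(=O)Oc1ccc(/C=C/C(=O)O)cc1 | intermediate
19 | (E)-4-acetoxycinnamoyl chloride | CC(=O)Oc1ccc(/C=C/C(=O)Cl)cc1 | intermediate
20 | 4-O-[(E)-4-acetoxycinnamoyl]-3-O-[(E)-3,4-diacetoxycinnamoyl]-1-O-Troc-1,5-quinide | CC(=O)Oc1ccc(/C=C/C(=O)O[C@H]2[C@H]3C[C@](OC(=O)OCC(Cl)(Cl)Cl)(C(=O)O3)C[C@H]2OC(=O)/C=C/c2ccc(OC(C)=O)c(OC(C)=O)c2)cc1 | intermediate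
21 | 4-O-[(E)-4-acetoxycinnamoyl]-3-O-[(E)-3,4-diacetoxycinnamoyl]-1,5-quinide (free 1-OH) | CC(=O)Oc1ccc(/C=C/C(=O)O[C@H]2[C@H]3C[C@](O)(C(=O)O3)C[C@H]2OC(=O)/C=C/c2ccc(OC(C)=O)c(OC(C)=O)c2)cc1 | intermediate
22 | 3-O-caffeoyl-4-O-(p-coumaroyl)quinic acid (caffeate on O3 cis to O4 and O1; free 5-OH trans to O4) | O=C(/C=C/c1ccc(O)cc1)O[C@H]1[C@H](O)C[C@](O)(C(=O)O)C[C@H]1OC(=O)/C=C/c1ccc(O)c(O)c1 | target

## Step count and least certain steps

Total: 16 steps. Longest linear sequence: 14 steps (steps 1–10, 12, 14, 15, 16, from 1).

**Step 4 (key step).** Oxygen may be delivered to the wrong face, because the tartrate has to override whatever preference the cis-fused acetonide imposes. The hindered trisubstituted alkene may also convert slowly, with gradual opening of the epoxy alcohol by isopropoxide. The fallback replaces reagent control by substrate direction. Starting from 5, the acetonide would be hydrolysed with aqueous acetic acid to 5-O-TBS-shikimyl alcohol F1, whose ring hydroxyls O3–H (allylic) and O4–H (homoallylic) lie on the required face. VO(acac)2-catalysed epoxidation with tBuOOH, which delivers oxygen syn to a ring hydroxyl in cyclohexenols, would give the epoxy triol (1S,2S)-1,2-epoxy-5-O-TBS-shikimyl alcohol F2. Re-ketalisation with 2,2-dimethoxypropane and PPTS would return to the route at 6.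

**Step 5.** Hydride may enter at the tertiary C1 by internal delivery from the C7 alkoxyaluminate. Opening at C2 may also be slow, because C2 is flanked by the C3–O bond and the trans-diaxial trajectory costs conformational energy. The fallback separates C–O cleavage from hydrogen delivery. Starting from 6, sodium benzeneselenolate (diphenyl diselenide, NaBH4, ethanol) would open the oxirane at C2 to give 2-phenylselanyl-5-O-TBS-3,4-O-isopropylidene-quinyl alcohol F3. Radical reduction of the C–Se bond with Bu3SnH and AIBN would return to the route at 7.

**Step 12.** Discrimination between the equatorial O3–H and the axial O4–H may be incomplete, and the first acyl group may migrate between the cis oxygens. The fallback reverses the order of acylation with a temporary silyl group. Starting from 12, TESCl and imidazole at low temperature would silylate the equatorial hydroxyl to give 3-O-TES-1-O-Troc-1,5-quinide F4. Acylation of O4 with 19 under DMAP would give 4-O-(4-acetoxycinnamoyl)-3-O-TES-1-O-Troc-1,5-quinide F5. HF·pyridine would remove the silyl group to give 4-O-(4-acetoxycinnamoyl)-1-O-Troc-1,5-quinide F6. Acylation of O3 with 15 would return to the route at 20, bypassing 16.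

**Step 14.** Acylation of the hindered axial O4–H may be slow, which gives time for DMAP-promoted migration of the 3-O-acyl group or acetyl transfer from the aryl acetates. The fallback builds the cinnamate by olefination. Starting from 16, esterification with (diethoxyphosphoryl)acetic acid and DCC, a small acylating agent that reacts through its ketene, would give 4-O-[(diethoxyphosphoryl)acetyl]-3-O-(3,4-diacetoxycinnamoyl)-1-O-Troc-1,5-quinide F7. A Horner–Wadsworth–Emmons reaction with 4-acetoxybenzaldehyde (LiCl, iPr2NEt, MeCN) would form the E alkene and return to the route at 20.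

## Further compounds

F1 | step 4 | 5-O-TBS-shikimyl alcohol (3,4-diol free) | O[C@H]1[C@H](O[Si](C)(C)C(C)(C)C)CC(CO)=C[C@H]1O
F2 | step 4 | (1S,2S)-1,2-epoxy-5-O-TBS-shikimyl alcohol (oxirane cis to O3 and O4) | O[C@H]1[C@H](O[Si](C)(C)C(C)(C)C)C[C@@]2(CO)O[C@H]2[C@H]1O
F3 | step 5 | 2-phenylselanyl-5-O-TBS-3,4-O-isopropylidene-quinyl alcohol (selenium trans to O1 and O3) | CC1(C)O[C@H]2[C@H](O[Si](C)(C)C(C)(C)C)C[C@](O)(CO)[C@H]([Se]c3ccccc3)[C@H]2O1
F4 | step 12 | 3-O-TES-1-O-Troc-1,5-quinide | O[C@H]1[C@H]2C[C@](OC(=O)OCC(Cl)(Cl)Cl)(C(=O)O2)C[C@H]1O[Si](CC)(CC)CC
F5 | step 12 | 4-O-[(E)-4-acetoxycinnamoyl]-3-O-TES-1-O-Troc-1,5-quinide | CC(=O)Oc1ccc(/C=C/C(=O)O[C@H]2[C@H]3C[C@](OC(=O)OCC(Cl)(Cl)Cl)(C(=O)O3)C[C@H]2O[Si](CC)(CC)CC)cc1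
F6 | step 12 | 4-O-[(E)-4-acetoxycinnamoyl]-1-O-Troc-1,5-quinide | CC(=O)Oc1ccc(/C=C/C(=O)O[C@H]2[C@H]3C[C@](OC(=O)OCC(Cl)(Cl)Cl)(C(=O)O3)C[C@H]2O)cc1
F7 | step 14 | 4-O-[(diethoxyphosphoryl)acetyl]-3-O-[(E)-3,4-diacetoxycinnamoyl]-1-O-Troc-1,5-quinide | CCOP(=O)(OCC)CC(=O)O[C@H]1[C@H]2C[C@](OC(=O)OCC(Cl)(Cl)Cl)(C(=O)O2)C[C@H]1OC(=O)/C=C/c1ccc(OC(C)=O)c(OC(C)=O)c1
A1 | alternative 1 | (S)-1-formylcyclohex-3-en-1-yl benzoate | C1=CC[C@](OC(=O)c2ccccc2)(C=O)CC1
A2 | alternative 1 | buta-1,3-diene | C=CC=C
A3 | alternative 1 | 2-(benzoyloxy)acrolein | C=C(OC(=O)c1ccccc1)C=O
A4 | alternative 2 | 3-dehydroquinic acid | O[C@H]1[C@H](O)C[C@](O)(C(=O)O)CC1=O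
A5 | alternative 2 | phosphoenolpyruvate (free acid) | C=C(OP(=O)(O)O)C(=O)O
A6 | alternative 2 | D-erythrose 4-phosphate | O=C[C@H](O)[C@H](O)COP(=O)(O)O
A7 | alternative 2 | (−)-quinic acid | O[C@H]1[C@H](O)C[C@](O)(C(=O)O)C[C@H]1O
A8 | alternative 3 | methyl 1,5-di-O-benzylquinate | O[C@H]1[C@H](OCc2ccccc2)C[C@](OCc2ccccc2)(C(=O)OC)C[C@H]1O
A9 | alternative 3 | methyl 2,4-bis(benzyloxy)-2-(2-oxoethyl)-5-oxopentanoate (C1 and C5 configured as in quinic acid) | O=C[C@H](OCc1ccccc1)C[C@](OCc1ccccc1)(C(=O)OC)CC=O
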